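**Plan**

- Cuts, in retrosynthetic order: the ring-B MOM ether; the C5–C6 bond of ring A (Claisen/Dieckmann), which opens the acylphloroglucinol to a β-diketone chain on a dihydropyran ester; the C6–C(=O) bond (dianion acylation by the ring-B ester); the C7–C8 bond (acetylation of the pyran 2-methyl); the pyran O1–C2 bond and the two prenyl C–C bonds.
- Enabling feature: ring A (C4a, C5, C6, C7, C8, C8a) is the enol form of a 2-acylcyclohexane-1,3,5-trione whose C8a oxygen is O1 of the dimethylpyran ring, tied back to C4a through C2–C3–C4. The pyran can therefore carry C5 as an ester and C8 as a methyl branch before ring A exists.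
- Forward: pyran ring first (step 2), chain grown at C8 and then C6 (steps 3 and 6), ring A closed and aromatised (step 7), phenol released (step 8); ring B is made separately (steps 4 and 5).
- Stereochemistry: none to set; the target has no stereocentre and the prenyl double bond is not stereogenic.

Key step: step 7

Remark: because the target is achiral, "single enantiomer" is taken to mean the compound exactly as drawn; the racemic centres of 3 and 14 are transient and disappear in the following transformation.

**Route**

Step 1
Reactants: 1 methyl acetoacetate; 2 prenyl bromide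
Product: 3 methyl 2-acetyl-5-methylhex-4-enoate (racemic)
Conditions: K2CO3, acetone, reflux (1 in 1.5-fold excess)
Reagents that add atoms: none
Why: C-alkylation of the stabilised β-keto ester enolate by the allylic bromide (acetoacetic ester alkylation, SN2) is standard, the excess of 1 suppresses dialkylation, and the new α-centre is racemic and becomes sp2 in step 2.

Step 2
Reactants: 3 methyl 2-acetyl-5-methylhex-4-enoate
Product: 4 methyl 2,6,6-trimethyl-5,6-dihydro-4H-pyran-3-carboxylate
Conditions: TfOH (5 mol %), CH2Cl2, 0 °C → rt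
Reagents that add atoms: none
Why: Markovnikov protonation of the trisubstituted alkene gives a tertiary cation that the ketone enol oxygen captures in a six-membered closure (acid-catalysed cycloisomerisation of a 2-prenyl-1,3-dicarbonyl compound), leaving the conjugated β-alkoxyacrylate.

Step 3
Reactants: 4 methyl 2,6,6-trimethyl-5,6-dihydro-4H-pyran-3-carboxylate
Product: 7 methyl 6,6-dimethyl-2-(2-oxopropyl)-5,6-dihydro-4H-pyran-3-carboxylate, via lithium dienolate 5 (not isolated), via lithium hemiaminal adduct 6 (not isolated)
Conditions: LDA (1.1 equiv), THF, −78 °C; then MeC(O)N(OMe)Me, −78 → −30 °C; aq. NH4Cl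
Reagents that add atoms: N-methoxy-N-methylacetamide, CC(=O)N(C)OC
Why: LDA deprotonates the 2-methyl group (γ-deprotonation of a β-alkoxy enoate, as with 2,2,6-trimethyl-1,3-dioxin-4-one) and dienolate 5 is acylated at its γ-carbon by the Weinreb amide (vinylogous Claisen acylation), adduct 6 holding the ketone back until the quench so that neither over-addition nor proton transfer occurs, while α-attack would build a quaternary carbon.

Step 4
Reactants: 8 methyl 3-(4-hydroxyphenyl)propanoate (methyl phloretate); 2 prenyl bromide
Product: 10 methyl 3-[4-hydroxy-3-(3-methylbut-2-en-1-yl)phenyl]propanoate, via sodium phenolate 9 (not isolated)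
Conditions: NaH (1.0 equiv), toluene, 0 °C → rt; then 2 (1.0 equiv), rt → 50 °C
Reagents that add atoms: none
Why: in toluene the sodium phenolate reacts as a tight ion pair at carbon, not oxygen (ortho-C-alkylation of a phenoxide in a non-polar medium); the para position is blocked and the two ortho positions are equivalent, so only O-prenyl ether and bis-prenylated material need to be separated.

Step 5
Reactants: 10 methyl 3-[4-hydroxy-3-(3-methylbut-2-en-1-yl)phenyl]propanoate
Product: 11 methyl 3-[4-(methoxymethoxy)-3-(3-methylbut-2-en-1-yl)phenyl]propanoate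
Conditions: MOMCl, i-Pr2NEt, CH2Cl2, 0 °C → rt
Reagents that add atoms: chloromethyl methyl ether (MOMCl), COCCl
Why: O-alkylation of the phenol with MOMCl and Hünig's base (standard MOM protection) gives an acetal that tolerates LDA and methoxide and leaves the ester and the prenyl group untouched.

Step 6
Reactants: 7 methyl 6,6-dimethyl-2-(2-oxopropyl)-5,6-dihydro-4H-pyran-3-carboxylate; 11 methyl 3-[4-(methoxymethoxy)-3-(3-methylbut-2-en-1-yl)phenyl]propanoate
Product: 13 methyl 2-{6-[4-(methoxymethoxy)-3-(3-methylbut-2-en-1-yl)phenyl]-2,4-dioxohexyl}-6,6-dimethyl-5,6-dihydro-4H-pyran-3-carboxylate, via dilithium dianion 12 (not isolated)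
Conditions: 7 (2.2 equiv), LDA (4.4 equiv), THF, −78 → −20 °C; then 11 (1.0 equiv), −78 → 0 °C; aq. NH4Cl
Reagents that add atoms: none
Why: two equivalents of LDA turn 7 into the 1,3-dianion 12 (first at the doubly activated ring-CH2, which also switches off the pyran ester as an electrophile, then at the terminal methyl), and the more basic terminal carbanion is acylated by ester 11 (Claisen condensation of a 1,3-dianion, as practised with β-diketone and keto-dioxinone dianions), the second equivalent of dianion taking up the acidic proton of the new β-diketone.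

Step 7
Reactants: 13 methyl 2-{6-[4-(methoxymethoxy)-3-(3-methylbut-2-en-1-yl)phenyl]-2,4-dioxohexyl}-6,6-dimethyl-5,6-dihydro-4H-pyran-3-carboxylate
Product: 15 1-(5,7-dihydroxy-2,2-dimethyl-3,4-dihydro-2H-chromen-6-yl)-3-[4-(methoxymethoxy)-3-(3-methylbut-2-en-1-yl)phenyl]propan-1-one, via trione tautomer 14 (not isolated)
Conditions: Mg(OMe)2 (3 equiv), MeOH, reflux; brief cold dilute HCl work-up
Reagents that add atoms: none
Why: Proposed new method: Mg(OMe)2 converts the β-diketone of 13 into its magnesium chelate, whose central carbon (future C6) adds to the ester carbonyl (future C5) held cis to the side chain across the C4a=C8a double bond, and loss of methoxide gives trione tautomer 14, which enolises at once to the aromatic chroman 15. The closest known reaction is the base-mediated Claisen-mode (Dieckmann-type) cyclisation of 3,5,7-triketo esters to acylphloroglucinols; the new element is that the 3-oxo group is masked as the pyran enol ether, so the electrophile is a β-alkoxyacrylate (vinylogous carbonate) ester. Ring A closes in a 6-exo-trig mode (6-(enolexo)-exo-trig for the diketonate), forming only the C5–C6 bond. No stereocentre is created. The step needs C- over O-acylation and Claisen over aldol closure: O-acylation gives an enol lactone that methoxide reopens whereas C-acylation is drained irreversibly by aromatisation, and an aldol adduct at C4a cannot aromatise because C4a carries no hydrogen, so the linear 6-acyl-5,7-dihydroxychroman follows from connectivity alone. A weak base in methanol is chosen so that only the diketone, not C8, is deprotonated and the ester stays electrophilic.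

Step 8
Reactants: 15 1-(5,7-dihydroxy-2,2-dimethyl-3,4-dihydro-2H-chromen-6-yl)-3-[4-(methoxymethoxy)-3-(3-methylbut-2-en-1-yl)phenyl]propan-1-one
Product: 16 1-(5,7-dihydroxy-2,2-dimethyl-3,4-dihydro-2H-chromen-6-yl)-3-[4-hydroxy-3-(3-methylbut-2-en-1-yl)phenyl]propan-1-one (CNP0080516.0)
Conditions: aq. HCl (3 M), MeOH, rt → 40 °C, stopped at full conversion
Reagents that add atoms: none
Why: acid-catalysed acetal exchange of the aryl MOM ether with methanol (standard MOM cleavage) frees the ring-B phenol, and dilute acid at low temperature should avoid cyclisation of the ortho-prenylphenol to a second chroman while the ketone, the ring-A chroman and the alkene stay inert.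

**Compound list**

1 | methyl acetoacetate | CC(=O)CC(=O)OC | starting material
2 | prenyl bromide (1-bromo-3-methylbut-2-ene) | CC(C)=CCBr | starting material
3 | methyl 2-acetyl-5-methylhex-4-enoate (racemic) | COC(=O)C(CC=C(C)C)C(C)=O | intermediate
4 | methyl 2,6,6-trimethyl-5,6-dihydro-4H-pyran-3-carboxylate | COC(=O)C1=C(C)OC(C)(C)CC1 | intermediate
5 | lithium dienolate of 4 (lithium methoxy(6,6-dimethyl-2-methylideneoxan-3-ylidene)methanolate) | [Li+].COC([O-])=C1CCC(C)(C)OC1=C | intermediate (not isolated)
6 | lithium 1-[3-(methoxycarbonyl)-6,6-dimethyl-5,6-dihydro-4H-pyran-2-yl]-2-[methoxy(methyl)amino]propan-2-olate | [Li+].COC(=O)C1=C(CC(C)([O-])N(C)OC)OC(C)(C)CC1 | intermediate (not isolated)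
7 | methyl 6,6-dimethyl-2-(2-oxopropyl)-5,6-dihydro-4H-pyran-3-carboxylate | COC(=O)C1=C(CC(C)=O)OC(C)(C)CC1 | intermediate
8 | methyl 3-(4-hydroxyphenyl)propanoate (methyl phloretate) | COC(=O)CCc1ccc(O)cc1 | starting material
9 | sodium 4-(3-methoxy-3-oxopropyl)phenolate | [Na+].COC(=O)CCc1ccc([O-])cc1 | intermediate (not isolated)
10 | methyl 3-[4-hydroxy-3-(3-methylbut-2-en-1-yl)phenyl]propanoate | COC(=O)CCc1ccc(O)c(CC=C(C)C)c1 | intermediate
11 | methyl 3-[4-(methoxymethoxy)-3-(3-methylbut-2-en-1-yl)phenyl]propanoate | COCOc1ccc(CCC(=O)OC)cc1CC=C(C)C | intermediate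
12 | dilithium dianion of 7 (deprotonated at the ring-CH2 and at the terminal methyl) | [Li+].[Li+].COC([O-])=C1CCC(C)(C)OC1=CC([O-])=C | intermediate (not isolated)
13 | methyl 2-{6-[4-(methoxymethoxy)-3-(3-methylbut-2-en-1-yl)phenyl]-2,4-dioxohexyl}-6,6-dimethyl-5,6-dihydro-4H-pyran-3-carboxylate (drawn as the diketo form) | COC(=O)C1=C(CC(=O)CC(=O)CCc2ccc(OCOC)c(CC=C(C)C)c2)OC(C)(C)CC1 | intermediate
14 | 6-{3-[4-(methoxymethoxy)-3-(3-methylbut-2-en-1-yl)phenyl]propanoyl}-2,2-dimethyl-3,4-dihydro-2H-chromene-5,7(6H,8H)-dione | COCOc1ccc(CCC(=O)C2C(=O)CC3=C(CCC(C)(C)O3)C2=O)cc1CC=C(C)C | intermediate (not isolated)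
15 | 1-(5,7-dihydroxy-2,2-dimethyl-3,4-dihydro-2H-chromen-6-yl)-3-[4-(methoxymethoxy)-3-(3-methylbut-2-en-1-yl)phenyl]propan-1-one | CC(C)=CCc1cc(CCC(=O)c2c(O)cc3c(c2O)CCC(C)(C)O3)ccc1OCOC | intermediate
16 | 1-(5,7-dihydroxy-2,2-dimethyl-3,4-dihydro-2H-chromen-6-yl)-3-[4-hydroxy-3-(3-methylbut-2-en-1-yl)phenyl]propan-1-one | CC(C)=CCc1cc(CCC(=O)c2c(O)cc3c(c2O)CCC(C)(C)O3)ccc1O | target

**Totals**

Total step count: 8. Longest linear sequence: 6 steps (steps 1, 2, 3, 6, 7, 8 from methyl acetoacetate); the ring-B branch (steps 4, 5) joins at step 6.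

**Steps most likely to fail**

1. Step 7. The chelated diketonate is a weak nucleophile and the donor-substituted ester a weak electrophile, so ring closure may be outpaced by methoxide-induced retro-Claisen cleavage of the diketone or by addition at C8a with opening of the pyran. The fallback uses known chemistry, sets out from 11 and comes back at 16, replacing steps 6–8. Ester 11 would be converted with MeNHOMe·HCl and i-PrMgCl (THF, −20 °C) into N-methoxy-N-methyl-3-[4-(methoxymethoxy)-3-(3-methylbut-2-en-1-yl)phenyl]propanamide F1. Separately, phloroglucinol and 2-methylbut-3-en-2-ol (BF3·OEt2, dioxane) would give 2,2-dimethylchroman-5,7-diol F2, which MOMCl and i-Pr2NEt convert into 5,7-bis(methoxymethoxy)-2,2-dimethylchroman F3. Directed ortho-lithiation of F3 (n-BuLi, TMEDA, THF, 0 °C) should occur between the two MOM ethers to give 6-lithio-5,7-bis(methoxymethoxy)-2,2-dimethylchroman F4. Acylation of F4 by F1 gives 1-[5,7-bis(methoxymethoxy)-2,2-dimethylchroman-6-yl]-3-[4-(methoxymethoxy)-3-(3-methylbut-2-en-1-yl)phenyl]propan-1-one F5, and aq. HCl in MeOH removes all three MOM groups to give 16.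

2. Step 6. Proton transfer (enolisation of ester 11, quenching of the dianion by the acidic product) and reaction at the internal carbanion may leave the acyl transfer incomplete. The fallback sets out from 11 and comes back at 13, replacing the Claisen condensation by aldol addition and oxidation. DIBAL-H (CH2Cl2, −78 °C) would reduce 11 to 3-[4-(methoxymethoxy)-3-(3-methylbut-2-en-1-yl)phenyl]propanal F6. Dianion 12 adds to F6 at −78 °C to give methyl 2-{4-hydroxy-6-[4-(methoxymethoxy)-3-(3-methylbut-2-en-1-yl)phenyl]-2-oxohexyl}-6,6-dimethyl-5,6-dihydro-4H-pyran-3-carboxylate F7 (racemic, the carbinol centre being destroyed next). Dess–Martin periodinane buffered with NaHCO3 oxidises F7 to 13.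

3. Step 4. O-alkylation of the ambident phenolate and a second prenylation at the other ortho position compete with mono ortho-C-alkylation, and traces of HBr may cyclise the product to a chroman. The fallback sets out from 8 and comes back at 11, replacing steps 4 and 5. NBS (MeCN, 0 °C) would brominate 8 ortho to the hydroxyl to give methyl 3-(3-bromo-4-hydroxyphenyl)propanoate F8. MOMCl and i-Pr2NEt give methyl 3-[3-bromo-4-(methoxymethoxy)phenyl]propanoate F9. Stille coupling of F9 with tributyl(3-methylbut-2-en-1-yl)stannane (Pd(PPh3)4, DMF, 100 °C) should install the linear prenyl group and deliver 11.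

**Further compounds**

F1 | step 7 | N-methoxy-N-methyl-3-[4-(methoxymethoxy)-3-(3-methylbut-2-en-1-yl)phenyl]propanamide | CON(C)C(=O)CCc1ccc(OCOC)c(CC=C(C)C)c1
F2 | step 7 | 2,2-dimethylchroman-5,7-diol | CC1(C)CCc2c(O)cc(O)cc2O1
F3 | step 7 | 5,7-bis(methoxymethoxy)-2,2-dimethylchroman | COCOc1cc(OCOC)c2CCC(C)(C)Oc2c1
F4 | step 7 | 6-lithio-5,7-bis(methoxymethoxy)-2,2-dimethylchroman | [Li]c1c(OCOC)cc2OC(C)(C)CCc2c1OCOC
F5 | step 7 | 1-[5,7-bis(methoxymethoxy)-2,2-dimethylchroman-6-yl]-3-[4-(methoxymethoxy)-3-(3-methylbut-2-en-1-yl)phenyl]propan-1-one | COCOc1ccc(CCC(=O)c2c(OCOC)cc3OC(C)(C)CCc3c2OCOC)cc1CC=C(C)C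
F6 | step 6 | 3-[4-(methoxymethoxy)-3-(3-methylbut-2-en-1-yl)phenyl]propanal | COCOc1ccc(CCC=O)cc1CC=C(C)C
F7 | step 6 | methyl 2-{4-hydroxy-6-[4-(methoxymethoxy)-3-(3-methylbut-2-en-1-yl)phenyl]-2-oxohexyl}-6,6-dimethyl-5,6-dihydro-4H-pyran-3-carboxylate (racemic) | COC(=O)C1=C(CC(=O)CC(O)CCc2ccc(OCOC)c(CC=C(C)C)c2)OC(C)(C)CC1
F8 | step 4 | methyl 3-(3-bromo-4-hydroxyphenyl)propanoate | COC(=O)CCc1ccc(O)c(Br)c1
F9 | step 4 | methyl 3-[3-bromo-4-(methoxymethoxy)phenyl]propanoate | COCOc1ccc(CCC(=O)OC)cc1Br
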